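(The runs were generated by integration for substances that don't exist; the scatter is artificial.)

Target lives far shorter than the flask named red runs: the south-east run falls from 7.7 % at 30.0 min to 0.6 % at 60.0 min, which I read as a half-life of 8.15 min, against 2.5 h for red.

| setting | north | south-east | red | blue |
|---|---|---|---|---|
| substrate | 1 M | 1.5 M | 2.0 M | 2.0 M |
| gas phase | 200 mM (held) | 200 mM (held) | 200 mM (held) | 200 mM (held) |
| remark | run made earlier | run made earlier |  |  |
| time |  |  | 2.5 h | 5.0 h |

- north (time / min: target / %, substrate / %): 25.0: 8.0, 3.9; 50.0: 0.5, 0; 80.0: 0, 0.9; 90.0: 0, 0.3; 120: 1.3, 0
- south-east (time / min: target / %, substrate / %): 10.0: 19.7, 31.6; 30.0: 7.7, 2.2; 60.0: 0.6, 0; 80.0: 0.9, 1.1; 120: 0, 0.3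

(standard deviation of a reading: 1 percentage point)

- the analysis behind the earlier runs scatters by 1 percentage point, standard deviation
- at the start none of the gas phase is in solution

- which of the two there is more of at the end, red (over-reaction product / target)
- which of the two there is more of at the end, blue (over-reaction product / target)
- target at the end, in percent of the substrate charged, red
- target at the end, in percent of the substrate charged, blue

I climb the time scales from the fastest. Substrate stands on the lowest rung: the south-east run, from 31.6 % at 10.0 min to 2.2 % at 30.0 min, reads as a half-life of 5.20 min, shorter than that of target. So at 30.0 min that flask holds more target than substrate, 7.7 % against 2.2 %.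

Target is the next rung. The north run reads 6.25 min, quicker than my figure, and I keep the slower one. It stays rough, since its last reading lies inside the scatter of 1 percentage point. The south-east target reads inside that scatter at 60.0 min, which counted from the charge is 7.36 half-lives.

The clock is the top rung. For red it holds 18.4 half-lives and for blue 36.8: this turnover count, the flask's time over the half-life of target, is what I carry. Counted from the charge as well, red's count is 2.50 times that south-east count, though neither earlier run stood at 2.0 M. I expect target inside the scatter in both flasks, with over-reaction product ahead of it.

The forecast says over-reaction product for red and over-reaction product for blue, with target at 0.2 % (range 0 % to 1.5 %) and 0 % (range 0 % to 1 %), on the ground that “even a several-fold slowdown leaves target essentially gone”.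

Red's 18.4 half-lives end at target 0 % and over-reaction product 55.8 %; blue's 36.8 end at 0 % and 55.8 %.

    gas phase ⇌ dissolved gas, rate k1*(csat - [dissolved gas]) (kL = 1.50 min⁻¹)
    substrate + dissolved gas → target (k = 0.450 L mol⁻¹ min⁻¹)
    substrate → side product (k = 0.0500 min⁻¹)
    dissolved gas → decomposed reagent (k = 0.0250 min⁻¹)
    2 dissolved gas → homo dimer (k = 0.250 L mol⁻¹ min⁻¹)
    target → over-reaction product (k = 0.130 min⁻¹)

The neighbour of red, charged with 0.80 M of substrate, runs the same 2.5 h. My count takes no charge, so it again holds 18.4 half-lives. That flask ends at target 0 %, with substrate, the limiting reagent, at 0 %. Its side product stands at 41.4 %, less than the 44.2 % in red, and its over-reaction product at 58.6 %.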